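**Retrosynthetic overview**
- The thioacetate is installed last from a primary alcohol (Mitsunobu); the alcohol travels through the route as a TBDPS ether.
- The only ring, the 2,3-dimethoxy-4-pyranone, comes from O-methylation of a 4-hydroxy-3-methoxy-2-pyranone, itself formed by DBU lactonisation of a 3,5-dioxo ester.
- Key C–C bond (future pyranone C5–C6): intermolecular aldol between the dianion of methyl 2-methoxy-3-oxopentanoate and the side-chain β,γ-unsaturated aldehyde, followed by oxidation.
- The aldehyde comes from an (E)-homoallylic alcohol made by zirconium-catalysed methylalumination of silyl-protected undec-10-yn-1-ol and opening of ethylene oxide; this sets the E alkene.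
- The keto ester comes from methyl 3-oxopentanoate by diazo transfer and O–H insertion into methanol.

Assumption: lehualide C has no stereogenic centre, so "single enantiomer" is read as the single (E)-alkene isomer drawn.

**Step 1**
Reactants: 1 methyl 3-oxopentanoate
Product: 2 methyl 2-diazo-3-oxopentanoate
Conditions: p-ABSA (1.1 equiv), Et3N (1.5 equiv), MeCN, 0 °C → rt
Reagents that add atoms: 4-acetamidobenzenesulfonyl azide (p-ABSA), CC(=O)Nc1ccc(cc1)S(=O)(=O)N=[N+]=[N-]
Why: Regitz diazo transfer to the doubly activated methylene of a β-keto ester is fast and high-yielding, and the sulfonamide by-product is removed by filtration.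

**Step 2**
Reactants: 2 methyl 2-diazo-3-oxopentanoate
Product: 3 methyl 2-methoxy-3-oxopentanoate (racemic)
Conditions: Rh2(OAc)4 (1 mol %), MeOH (5 equiv), CH2Cl2, 40 °C
Reagents that add atoms: methanol, CO
Why: Rhodium-carbenoid O–H insertion into methanol places the methoxy group at C2 cleanly, and the racemic stereocentre created is erased in step 8.

**Step 3**
Reactants: 4 undec-10-yn-1-ol
Product: 5 tert-butyl(diphenyl)(undec-10-yn-1-yloxy)silane
Conditions: TBDPSCl (1.1 equiv), imidazole (2 equiv), DMF, rt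
Reagents that add atoms: tert-butylchlorodiphenylsilane, CC(C)(C)[Si](Cl)(c1ccccc1)c1ccccc1
Why: Imidazole-promoted silylation of a primary alcohol gives a TBDPS ether that withstands AlMe3, strong base, DBU and methyl triflate later on.

**Step 4**
Reactants: 5 tert-butyl(diphenyl)(undec-10-yn-1-yloxy)silane
Product: 8 (E)-13-[(tert-butyldiphenylsilyl)oxy]-4-methyltridec-3-en-1-ol, via alkenyldimethylalane 6 (not isolated), via lithium alkenyl(butyl)dimethylalanate 7 (not isolated)
Conditions: AlMe3 (2.5 equiv), Cp2ZrCl2 (0.25 equiv), CH2Cl2, 0 °C → rt; volatiles evaporated; n-BuLi (1.1 equiv), hexane/THF, –78 → 0 °C; ethylene oxide (3 equiv, THF solution), –78 °C → rt; aq. KNaC4H4O6 work-up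
Reagents that add atoms: trimethylaluminium, C[Al](C)C; ethylene oxide, C1CO1
Why: Negishi zirconium-catalysed carboalumination adds methyl and aluminium syn across the terminal alkyne (methyl to the internal carbon), and the derived alanate opens ethylene oxide with retention at the alkenyl carbon, so the E trisubstituted alkene is fixed here.

**Step 5**
Reactants: 8 (E)-13-[(tert-butyldiphenylsilyl)oxy]-4-methyltridec-3-en-1-ol
Product: 9 (E)-13-[(tert-butyldiphenylsilyl)oxy]-4-methyltridec-3-enal
Conditions: Dess–Martin periodinane (1.3 equiv), NaHCO3 (5 equiv), CH2Cl2, 0 °C → rt; Na2S2O3/NaHCO3 work-up; short silica plug, used at once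
Reagents that add atoms: none
Why: Buffered Dess–Martin oxidation is neutral enough to deliver the β,γ-unsaturated aldehyde without migration of the alkene into conjugation.

**Step 6**
Reactants: 3 methyl 2-methoxy-3-oxopentanoate; 9 (E)-13-[(tert-butyldiphenylsilyl)oxy]-4-methyltridec-3-enal
Product: 11 methyl (E)-17-[(tert-butyldiphenylsilyl)oxy]-5-hydroxy-2-methoxy-4,8-dimethyl-3-oxoheptadec-7-enoate (diastereomer mixture), via sodium lithium dienediolate 10 (not isolated)
Conditions: 3 (1.5 equiv), NaH (1.05 equiv per 3), THF, 0 °C; n-BuLi (1.0 equiv per 3), 0 °C, 30 min; 9 (1.0 equiv), –78 °C, 1 h; AcOH quench at –78 °C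
Reagents that add atoms: none
Why: In this Weiler dianion aldol the more reactive γ-carbanion (C4) adds to the aldehyde at –78 °C faster than it enolises it, and the three uncontrolled stereocentres formed are all destroyed in steps 7 and 8.

**Step 7**
Reactants: 11 methyl (E)-17-[(tert-butyldiphenylsilyl)oxy]-5-hydroxy-2-methoxy-4,8-dimethyl-3-oxoheptadec-7-enoate
Product: 12 methyl (E)-17-[(tert-butyldiphenylsilyl)oxy]-2-methoxy-4,8-dimethyl-3,5-dioxoheptadec-7-enoate (enol tautomers)
Conditions: Dess–Martin periodinane (1.5 equiv), NaHCO3 (5 equiv), CH2Cl2, rt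
Reagents that add atoms: none
Why: Dess–Martin oxidation of the β-hydroxy ketone to the 1,3-diketone is non-basic, which avoids retro-aldol cleavage and alkene migration.

**Step 8**
Reactants: 12 methyl (E)-17-[(tert-butyldiphenylsilyl)oxy]-2-methoxy-4,8-dimethyl-3,5-dioxoheptadec-7-enoate
Product: 13 6-[(E)-12-[(tert-butyldiphenylsilyl)oxy]-3-methyldodec-2-en-1-yl]-4-hydroxy-3-methoxy-5-methyl-2H-pyran-2-one
Conditions: DBU (2 equiv), toluene, rt → 50 °C; 10% aq. citric acid work-up
Reagents that add atoms: none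
Why: In this base-mediated enol lactonisation the C5 enolate oxygen attacks the methyl ester, and tautomerisation to the aromatic 4-hydroxy-2-pyranone drives the closure; DBU only deprotonates the acidic C4 position and then the hydroxypyranone, so the skipped alkene is left alone.

**Step 9**
Reactants: 13 6-[(E)-12-[(tert-butyldiphenylsilyl)oxy]-3-methyldodec-2-en-1-yl]-4-hydroxy-3-methoxy-5-methyl-2H-pyran-2-one
Product: 15 6-[(E)-12-[(tert-butyldiphenylsilyl)oxy]-3-methyldodec-2-en-1-yl]-2,3-dimethoxy-5-methyl-4H-pyran-4-one, via hydroxypyrylium triflate 14 (not isolated)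
Conditions: MeOTf (1.5 equiv), CH2Cl2, 0 °C → rt; then sat. aq. NaHCO3
Reagents that add atoms: methyl trifluoromethanesulfonate, COS(=O)(=O)C(F)(F)F
Why: Regioselective O-methylation with a hard methylating agent occurs at the lactone carbonyl oxygen of the neutral hydroxypyranone to give an aromatic 4-hydroxy-2-methoxypyrylium salt, which loses a proton on basic work-up to give the 2-methoxy-4-pyranone.

**Step 10**
Reactants: 15 6-[(E)-12-[(tert-butyldiphenylsilyl)oxy]-3-methyldodec-2-en-1-yl]-2,3-dimethoxy-5-methyl-4H-pyran-4-one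
Product: 16 6-[(E)-12-hydroxy-3-methyldodec-2-en-1-yl]-2,3-dimethoxy-5-methyl-4H-pyran-4-one
Conditions: TBAF (1.5 equiv), AcOH (1.5 equiv), THF, rt
Reagents that add atoms: none
Why: Fluoride-mediated desilylation buffered with acetic acid frees the primary alcohol without touching the methoxypyranone or the alkene.

**Step 11**
Reactants: 16 6-[(E)-12-hydroxy-3-methyldodec-2-en-1-yl]-2,3-dimethoxy-5-methyl-4H-pyran-4-one
Product: 17 lehualide C, S-[(E)-12-(5,6-dimethoxy-3-methyl-4-oxo-4H-pyran-2-yl)-10-methyldodec-10-en-1-yl] ethanethioate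
Conditions: PPh3 (1.5 equiv), DIAD (1.5 equiv), THF, 0 °C, 30 min; then 16 and AcSH (1.5 equiv), 0 °C → rt
Reagents that add atoms: thioacetic acid, CC(=O)S
Why: Mitsunobu thioesterification converts the unhindered primary alcohol directly into the base-sensitive thioacetate under neutral conditions as the last operation.

**Compound list**
1 | methyl 3-oxopentanoate | CCC(=O)CC(=O)OC | starting material
2 | methyl 2-diazo-3-oxopentanoate | CCC(=O)C(=[N+]=[N-])C(=O)OC | intermediate
3 | methyl 2-methoxy-3-oxopentanoate (racemic) | CCC(=O)C(OC)C(=O)OC | intermediate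
4 | undec-10-yn-1-ol | C#CCCCCCCCCCO | starting material
5 | tert-butyl(diphenyl)(undec-10-yn-1-yloxy)silane | C#CCCCCCCCCCO[Si](c1ccccc1)(c1ccccc1)C(C)(C)C | intermediate
6 | [(E)-11-[(tert-butyldiphenylsilyl)oxy]-2-methylundec-1-en-1-yl]dimethylalane | C[Al](C)/C=C(\C)CCCCCCCCCO[Si](c1ccccc1)(c1ccccc1)C(C)(C)C | intermediate (not isolated)
7 | lithium butyl[(E)-11-[(tert-butyldiphenylsilyl)oxy]-2-methylundec-1-en-1-yl]dimethylalanate | [Li+].CCCC[Al-](C)(C)/C=C(\C)CCCCCCCCCO[Si](c1ccccc1)(c1ccccc1)C(C)(C)C | intermediate (not isolated)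
8 | (E)-13-[(tert-butyldiphenylsilyl)oxy]-4-methyltridec-3-en-1-ol | OCC/C=C(\C)CCCCCCCCCO[Si](c1ccccc1)(c1ccccc1)C(C)(C)C | intermediate
9 | (E)-13-[(tert-butyldiphenylsilyl)oxy]-4-methyltridec-3-enal | O=CC/C=C(\C)CCCCCCCCCO[Si](c1ccccc1)(c1ccccc1)C(C)(C)C | intermediate
10 | sodium lithium dianion (1,3-dienediolate) of methyl 2-methoxy-3-oxopentanoate | [Na+].[Li+].CC=C([O-])C(OC)=C([O-])OC | intermediate (not isolated)
11 | methyl (E)-17-[(tert-butyldiphenylsilyl)oxy]-5-hydroxy-2-methoxy-4,8-dimethyl-3-oxoheptadec-7-enoate (diastereomer mixture) | COC(=O)C(OC)C(=O)C(C)C(O)C/C=C(\C)CCCCCCCCCO[Si](c1ccccc1)(c1ccccc1)C(C)(C)C | intermediate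
12 | methyl (E)-17-[(tert-butyldiphenylsilyl)oxy]-2-methoxy-4,8-dimethyl-3,5-dioxoheptadec-7-enoate | COC(=O)C(OC)C(=O)C(C)C(=O)C/C=C(\C)CCCCCCCCCO[Si](c1ccccc1)(c1ccccc1)C(C)(C)C | intermediate
13 | 6-[(E)-12-[(tert-butyldiphenylsilyl)oxy]-3-methyldodec-2-en-1-yl]-4-hydroxy-3-methoxy-5-methyl-2H-pyran-2-one | COc1c(O)c(C)c(C/C=C(\C)CCCCCCCCCO[Si](c2ccccc2)(c2ccccc2)C(C)(C)C)oc1=O | intermediate
14 | 6-[(E)-12-[(tert-butyldiphenylsilyl)oxy]-3-methyldodec-2-en-1-yl]-4-hydroxy-2,3-dimethoxy-5-methylpyrylium trifluoromethanesulfonate | COc1[o+]c(C/C=C(\C)CCCCCCCCCO[Si](c2ccccc2)(c2ccccc2)C(C)(C)C)c(C)c(O)c1OC.[O-]S(=O)(=O)C(F)(F)F | intermediate (not isolated)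
15 | 6-[(E)-12-[(tert-butyldiphenylsilyl)oxy]-3-methyldodec-2-en-1-yl]-2,3-dimethoxy-5-methyl-4H-pyran-4-one | COc1oc(C/C=C(\C)CCCCCCCCCO[Si](c2ccccc2)(c2ccccc2)C(C)(C)C)c(C)c(=O)c1OC | intermediate
16 | 6-[(E)-12-hydroxy-3-methyldodec-2-en-1-yl]-2,3-dimethoxy-5-methyl-4H-pyran-4-one | COc1oc(C/C=C(\C)CCCCCCCCCO)c(C)c(=O)c1OC | intermediate
17 | lehualide C | COc1oc(C/C=C(\C)CCCCCCCCCSC(C)=O)c(C)c(=O)c1OC | target

**Totals**
Total step count: 11. Longest linear sequence: 9 steps (4 → 17, steps 3 to 11); the keto ester branch (steps 1 and 2) joins at step 6.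

**Three steps most likely to fail, with fallbacks**

Step 6 (dianion aldol with an enolisable β,γ-unsaturated aldehyde; risk of aldehyde enolisation or alkene migration under strongly basic conditions). The fallback sets out from 3 and comes back at 11. Keto ester 3 is converted with Me3SiCl and Et3N into methyl 2-methoxy-3-[(trimethylsilyl)oxy]pent-2-enoate F3, which is deprotonated with LiN(i-Pr)2 at –78 °C and silylated again to give 1,2-dimethoxy-1,3-bis[(trimethylsilyl)oxy]penta-1,3-diene F4. This bis-silyl dienol ether is added to aldehyde 9 with TiCl4 in CH2Cl2 at –78 °C (vinylogous Mukaiyama aldol at the terminal carbon); aqueous work-up removes the silyl groups and gives 11, with the aldehyde never exposed to a strong base.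

Step 9 (O-methylation; risk of the wrong regioisomer or of acid damage to the alkene or silyl ether on a late intermediate). The fallback sets out from 3 (and from 5 for the side chain) and comes back at 15. Dianion 10 is added to acetaldehyde to give methyl 5-hydroxy-2-methoxy-4-methyl-3-oxohexanoate F5, which is oxidised with Dess–Martin periodinane to methyl 2-methoxy-4-methyl-3,5-dioxohexanoate F6. DBU cyclises this to 4-hydroxy-3-methoxy-5,6-dimethyl-2H-pyran-2-one F7, and MeOTf methylates it to 2,3-dimethoxy-5,6-dimethyl-4H-pyran-4-one F8, a robust compound from which any regioisomer is easily separated. In parallel, alkenylalane 6 (from 5) is trapped with paraformaldehyde to give (E)-12-[(tert-butyldiphenylsilyl)oxy]-3-methyldodec-2-en-1-ol F9, which CBr4 and PPh3 convert into (E)-[(12-bromo-10-methyldodec-10-en-1-yl)oxy](tert-butyl)diphenylsilane F10. The C6 methyl group of F8 is deprotonated with LiN(SiMe3)2 in THF at –78 °C and the resulting vinylogous enolate is alkylated with F10 to give 15.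

Step 4 (one-pot carboalumination, alanate formation and epoxide opening; risk of low conversion in the epoxide opening). The fallback sets out from 5 and comes back at 8. After the same carboalumination, alkenylalane 6 is quenched with iodine (I2) to give (E)-tert-butyl[(11-iodo-10-methylundec-10-en-1-yl)oxy]diphenylsilane F1. Suzuki–Miyaura coupling with potassium vinyltrifluoroborate (CH2=CHBF3K), PdCl2(dppf) and Cs2CO3 in THF/H2O at 70 °C gives (E)-tert-butyl[(10-methyltrideca-10,12-dien-1-yl)oxy]diphenylsilane F2. Chemoselective hydroboration of the terminal vinyl group with disiamylborane in THF at 0 °C, followed by NaOH/H2O2, returns homoallylic alcohol 8 with the E alkene intact.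

**Further compounds**
F1 | step 4 | (E)-tert-butyl[(11-iodo-10-methylundec-10-en-1-yl)oxy]diphenylsilane | I/C=C(\C)CCCCCCCCCO[Si](c1ccccc1)(c1ccccc1)C(C)(C)C
F2 | step 4 | (E)-tert-butyl[(10-methyltrideca-10,12-dien-1-yl)oxy]diphenylsilane | C=C/C=C(\C)CCCCCCCCCO[Si](c1ccccc1)(c1ccccc1)C(C)(C)C
F3 | step 6 | methyl 2-methoxy-3-[(trimethylsilyl)oxy]pent-2-enoate | CCC(O[Si](C)(C)C)=C(OC)C(=O)OC
F4 | step 6 | 1,2-dimethoxy-1,3-bis[(trimethylsilyl)oxy]penta-1,3-diene | CC=C(O[Si](C)(C)C)C(OC)=C(OC)O[Si](C)(C)C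
F5 | step 9 | methyl 5-hydroxy-2-methoxy-4-methyl-3-oxohexanoate (diastereomer mixture) | COC(=O)C(OC)C(=O)C(C)C(C)O
F6 | step 9 | methyl 2-methoxy-4-methyl-3,5-dioxohexanoate | COC(=O)C(OC)C(=O)C(C)C(C)=O
F7 | step 9 | 4-hydroxy-3-methoxy-5,6-dimethyl-2H-pyran-2-one | COc1c(O)c(C)c(C)oc1=O
F8 | step 9 | 2,3-dimethoxy-5,6-dimethyl-4H-pyran-4-one | COc1oc(C)c(C)c(=O)c1OC
F9 | step 9 | (E)-12-[(tert-butyldiphenylsilyl)oxy]-3-methyldodec-2-en-1-ol | OC/C=C(\C)CCCCCCCCCO[Si](c1ccccc1)(c1ccccc1)C(C)(C)C
F10 | step 9 | (E)-[(12-bromo-10-methyldodec-10-en-1-yl)oxy](tert-butyl)diphenylsilane | BrC/C=C(\C)CCCCCCCCCO[Si](c1ccccc1)(c1ccccc1)C(C)(C)C
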